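The numbers of this flask stand for no real mixture; no experiment stands behind them.

The chemist at this bench is you: you charge the same mixture into the flasks below, build tris adduct through a chain of reagent steps, and watch by-product, released at each of those steps, turn tris adduct into side product.

| flask | starting material | reagent | temperature | time | remark |
|---|---|---|---|---|---|
| east | 0.010 M | 1.00 equiv | 120 °C | 1.0 h |  |
| south-west | 0.010 M | 1.00 equiv |  | 1.0 h | at 90 °C until 30 min, from then on at 120 °C |
| south-east | 0.010 M | 1.00 equiv | 90 °C | 1.0 h |  |
| north-east | 0.010 M | 1.00 equiv | 105 °C | 1.0 h |  |

    starting material + reagent → mono adduct + by-product (k1 = 0.011 M⁻¹ s⁻¹, Ea1 = 72.0 kJ mol⁻¹)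
    reagent + mono adduct → double product + by-product (k2 = 0.016 M⁻¹ s⁻¹, Ea2 = 59.0 kJ mol⁻¹)
    reagent + double product → tris adduct + by-product (k3 = 0.013 M⁻¹ s⁻¹, Ea3 = 55.0 kJ mol⁻¹)
    crystals ⇌ tris adduct, rate k4*(cs4 - [tris adduct]) while solid is left; crystals form when [tris adduct] > cs4 (cs4 = 4.1 mM, k4 = 0.046 s⁻¹)
    tris adduct + by-product → side product (k5 = 0.018 M⁻¹ s⁻¹, Ea5 = 68.0 kJ mol⁻¹)
    (constants at 90 °C)

- what is said of tris adduct includes crystals
- crystals is a solid; its amount is given per volume of the solution
- the list of constants is for 90 °C, to be carried to other temperatures by the activation energies

- the best flask by share of tris adduct in all that became tris adduct or side product; "all alike" if 1.5 percentage points covers them all (east / south-west / south-east / north-east / all alike)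
- share of tris adduct in all that became tris adduct or side product, east
- share of tris adduct in all that became tris adduct or side product, south-west
- share of tris adduct in all that became tris adduct or side product, south-east
- share of tris adduct in all that became tris adduct or side product, north-east

Reckon the rate, not the concentrations. At 90 °C reagent starts to be spent at 3.96 mM h⁻¹, which is the first-step constant k times the starting-material charge c times the equal reagent charge. Heating to 120 °C multiplies this by 6.17, and heating to 105 °C by 2.58.

In this reckoning the spending slows as the reagent falls. Starting material that is used up reappears first as mono adduct and double product, which take up reagent too, with constants 0.016 M⁻¹ s⁻¹ and 0.013 M⁻¹ s⁻¹ beside 0.011 M⁻¹ s⁻¹, so I treat the reagent as pseudo-first-order. Then τ = 1/(kc), 2.53 h at 90 °C, is the reagent lifetime, and I shorten it by those same factors on heating, an approximation, since 59.0 kJ mol⁻¹ and 55.0 kJ mol⁻¹ are lower than 72.0 kJ mol⁻¹.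

Let n be the lifetimes elapsed, summed piece by piece if the temperature changes. By this count the fraction e^(−n) of the reagent is left, and at a fixed temperature the rate has fallen by the factor e^n. You get n = 0.396 south-east, 1.02 north-east, 1.42 south-west and 2.44 east, where by this count the spending ends 11.5-fold slower than it began.

Tris adduct is lost on the same clock. With S the side-product constant over k, which is 1.64 at 90 °C and 1.48 at 120 °C, a molecule present from the first moment has lived through L = S(n − 1 + e^(−n)) of its own lifetimes. It survives as e^(−L). Later molecules have a shorter stretch of this exposure behind them, so I take this as an estimated floor on the share: 89.3% south-east and 10.4% east. South-east has the fewest lifetimes behind it, so I rank it first, and my reckoning stops at that ranking and those floors.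

The forecast does give shares, and they are its numbers, not mine: 33% east (27% to 40%), 61% south-west (55% to 67%), 95% south-east (93% to 96.5%) and 74% north-east (69% to 79%), with south-east best. Its ground: “Loss is therefore smallest at 90 °C.”

The flasks give 94.9% south-east, 74.5% north-east, 60.7% south-west and 31.1% east, so south-east is best. In the south-east flask the reagent reads 66% of its charge at 1.00 h, against 67.3% from τ. Now leave that south-east flask until 10.0 h, which is 3.95 lifetimes, more than the 2.44 of the east flask. The count says 1.92% of the reagent is left, the flask reads 1.33%, and its share has fallen to 6.09%.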